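The constants used here are assumed; the rest is arithmetic.

Slowness was what I had to reckon with in the flask, where solid Q feeds L to J and G.

    J ⇌ G (k1 = 0.0062 s⁻¹)
    L + J → L.J (k2 = 0.024 L mol⁻¹ s⁻¹)
    L + G → L.G (k3 = 0.0091 L mol⁻¹ s⁻¹)
    Q ⇌ L, rate k4*(cs4 - [L]) while solid is left; crystals form when [L] > cs4 (cs4 = 18 mM, k4 = 0.0051 s⁻¹)
    L.J ⇌ L.G (k5 = 0.0028 s⁻¹)
J 0.20 M; Q 0.500 M; G 0.20 M; time 2.0 h
1. L.J at 2.0 h, in percent of the J and G together charged
2. the change that raises the amount of L.J at 2.0 h, in percent of the J and G together charged most ("none" if none brings more than 2 percentage points) (dawn / summer / none)
3. amount of L.J at 2.0 h, in percent of the J and G together charged, after summer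
- dawn: doubling the solubility in step 4, all else as stated
- summer: doubling the dissolution coefficient of step 4, all else as stated
- L is single-handed; J and G are mirror images of each other, charged as a racemate, each of them at the stated concentration
- given per volume of solution although it is solid: Q
- at the start none of Q is in solution
- run time (flask): 2.0 h
- the handed part of L does not stay in what it makes, so the products of the two hands are mirror images too

J and G interconvert with a relaxation half-life of 0.932 min and the products with 2.06 min, both short against 2.0 h. So I treated the two hands as one substrate, amount S, with mean constant 0.0166 L mol⁻¹ s⁻¹, and took L.J as half the product.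

L relaxes with a half-life near 0.986 min, also shorter than 2.0 h. So I held it in quasi-steady state at solubility × K/(K+S), where K is the crossover amount 0.308 M, the substrate at which L is consumed with the dissolution coefficient itself.

Summing over time gives a ledger: feed = K·ln(charge/S) + (charge − S) + L, with feed 0.661 M. Of that feed, the term K·ln(charge/S) is never delivered, and in this reckoning the solid outlasts the run, because the charge of Q is more than the substrate charge plus a full solubility of L.

Freezing L at its quasi-steady value for the full substrate charge, 0.00783 M (pseudo-first-order), gave S = 0.157 M. But L rises as S falls, so I subtracted the ledger's shortfall times S/(K+S), which gave 0.117 M and L.J at 35.4 %.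

Summer doubles K and feed, and the same steps gave 40.4 %. Dawn doubles the frozen L, and that estimate, before any correction, gave 42.3 %, more than summer, so I chose dawn.

The forecast said 35.1 %, dawn and 40 %, holding that “the rate difference between the hands hardly matters”.

The simulation gave 35.1 %, dawn (a gain of 12 percentage points, against 5 points for summer) and 40.1 %.

In the flask at 2.00 h, the formula fed with the read J and G gives L at 0.0129 M, against 0.0128 M read. The neighbour flask, read at 30 min, has the same K. Frozen L gave S = 0.317 M, and the correction took off 6.15 × 10⁻⁴ M, so I reckoned L.J at 10.5 %. That neighbour flask held J 39.3 %, G 39.7 % and L.J 10.9 %.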